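The slowness of this flask struck me first. It is the north-west run itself, followed until it seemed to stand still.

| setting | north-west | east | flask |
|---|---|---|---|
| starting material | 1.6 M | 1.6 M | 1.6 M |
| coupling partner | 1.6 M | 1.6 M | 1.60 M |
| protic impurity | 0.080 M | 0.080 M | 0.0800 M |
| free catalyst | 8 mM | 12 mM | 8.0 mM |
| temperature | 40 °C | 35 °C | 40 °C |
| remark | the very flask that is asked about, followed so far | run made earlier |  |
| time |  |  | 15 h |

| run | time / h | target / % | starting material / % |
|---|---|---|---|
| north-west | 1.00 | 5.7 | 64.4 |
| north-west | 3.00 | 9.2 | 49.3 |
| north-west | 5.00 | 11.6 | 45.2 |
| north-west | 8.00 | 11.0 | 44.1 |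
| north-west | 12.0 | 11.5 | 43.7 |
| north-west | 15.0 | 11.1 | 44.6 |
| east | 0.500 | 2.0 | 73.3 |
| east | 1.00 | 6.5 | 59.2 |
| east | 1.50 | 8.6 | 50.1 |
| east | 2.00 | 11.9 | 45.0 |
| east | 2.50 | 12.4 | 38.3 |
| east | 3.00 | 13.5 | 35.4 |

(each reading ± 0.5 percentage points)

- target taken out counts as made
- steps under discussion: coupling partner + catalyst intermediate -> free catalyst + target; starting material + protic impurity -> quenched substrate; target + free catalyst <-> isomer of the product + free catalyst; free catalyst + open intermediate <-> catalyst intermediate; starting material + free catalyst -> free catalyst + open intermediate; free catalyst -> spent catalyst
- additions bring no volume worth counting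

- violet: at 15 h add free catalyst, 100% of the amount charged, then wait 8.0 h
- ochre: at 15 h take out 90% of the target then present, then wait 8.0 h
- grey: change nothing and wait 8.0 h more
- green: at 15 h raise the temperature by 20 K, then wait 8.0 h
- blue: at 15 h add coupling partner, 50.0% of the amount charged, then wait 8.0 h

* target, in percent of the starting material first charged, at 15 h
* what to do for the largest gain in target; "none" if nothing gains more than 2 percentage points (violet / ochre / grey / green / blue / none)
* target present, with what was taken out counted in, in percent of the starting material first charged, after violet
* target present, with what was taken out counted in, in percent of the starting material first charged, after blue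

In the north-west flask, the last four target readings averaged 11.3%. Starting material read 45.2% at 5.00 h and 44.6% at 15.0 h. So the north-west flask had stalled with starting material present. I therefore suspected the catalyst, since the step to spent catalyst was under discussion.

My next step used that suspicion. With 1.6 M of starting material on 8 mM of catalyst, the plateau gives 22.6 turnovers. I call this the lifetime output, a turnover number: target made per catalyst charged before the stop.

The weak link was the stop itself, since an equilibrium also stands still. So I turned to the east run, with 12 mM of catalyst at 35 °C. There target reached 13.5% by 3.00 h, higher than the plateau, and starting material fell to 35.4%, lower than in the north-west flask. Catalyst charge and temperature both differ between these runs, so this was a reading and not a proof, but I kept the catalyst stop. The east output had reached 18.0 turnovers and was still climbing, which is less than the north-west output.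

I committed to 11.3% at 15 h. I expected a second equal charge of catalyst to earn the same output, reaching 22.6%, and expected no gain from the other options.

The forecast gave 11.3% now, violet as best, 21% after that addition, which is lower than my figure, and 11.3% after adding partner. Its ground was this: “The plateau is therefore a dead-catalyst stall, not an equilibrium.”

The simulated flask gave 11.8%, chose violet with a gain of 9.1 percentage points, and reached 21.0% after it and 11.8% after adding partner.

    coupling partner + catalyst intermediate → free catalyst + target (k = 0.0430 /M/s, Ea = 57.0 kJ/mol)
    starting material + protic impurity → quenched substrate (k = 0.00130 /M/s, Ea = 75.0 kJ/mol)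
    target + free catalyst ⇌ isomer of the product + free catalyst, rate k3*[free catalyst]*[target] forward; the back reaction follows from the equilibrium constant (K = 1.70, k = 0.0500 /M/s, Ea = 72.0 kJ/mol, ΔH = −43.0 kJ/mol)
    free catalyst + open intermediate ⇌ catalyst intermediate (K = 0.730 /M, k = 0.0470 /M/s, Ea = 69.0 kJ/mol, ΔH = 33.0 kJ/mol)
    starting material + free catalyst → free catalyst + open intermediate (k = 0.0190 /M/s, Ea = 52.0 kJ/mol)
    free catalyst → spent catalyst (k = 2.00 × 10⁻⁴ /s, Ea = 106 kJ/mol)
    (constants at 40 °C)

The forecast held. Striking out the conversion of free catalyst into spent catalyst lifts target at 15 h from 11.8% to 33.3%, the largest single effect though not the whole shortfall. Free catalyst stood at 0.00909% of its charge by then, and at 150 h target still read 11.8%. The second charge earned 18.2 turnovers of net target, fewer than the first. For a neighbour flask, the same but with 0.014 M of free catalyst, the output read from the north-west run predicts 19.8%. The simulation gives 19.3%.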